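I began with the easy step: each reading y, the left-handed product as a fraction of both substrates charged, became E = −ln(1 − y).

| flask | left-handed substrate | right-handed substrate | partner | remark | time |
|---|---|---|---|---|---|
| violet | 0.10 M | 0.10 M | 0.40 M | the very flask that is asked about, followed so far |  |
| amber | 0.15 M | 0.15 M | 0.40 M | run made earlier |  |
| flask | 0.10 M | 0.10 M | 0.400 M |  | 30 min |

| run | time / min | left-handed product / % |
|---|---|---|
| violet | 2.00 | 5.3 |
| violet | 4.00 | 8.3 |
| violet | 6.00 | 11.5 |
| violet | 12.0 | 14.6 |
| violet | 25.0 | 18.8 |
| amber | 3.00 | 5.9 |
| amber | 6.00 | 10.9 |
| amber | 10.0 | 13.4 |
| amber | 12.0 | 14.6 |
| amber | 15.0 | 15.4 |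

(standard deviation of a reading: 0.5 percentage points)

- partner is single-handed; left-handed substrate and right-handed substrate are mirror images of each other, charged as a racemate, each of them at the stated concentration
- what is taken out of left-handed product is counted as made
- what may be going on: left-handed substrate <-> right-handed substrate; partner + right-handed substrate -> right-handed product; partner + left-handed substrate -> left-handed product; partner <-> dormant form; partner -> decomposition product; partner -> decomposed reagent
- additions bring no volume worth counting
- the handed part of partner does not stay in what it makes, so the products of the two hands are mirror images too

- cedar: at 30 min add left-handed substrate, 50.0 % of the amount charged, then wait 1.0 h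
- alder: at 30 min take out 90 % of the left-handed product then present, then wait 1.0 h
- ash: at 30 min add partner, 100 % of the amount charged, then wait 1.0 h
- oak: change nothing and wait 1.0 h more

1. left-handed product, in percent of the left-handed substrate and right-handed substrate together first charged, at 30 min
2. which option adds most left-handed product ("none" when 2 percentage points or less is all one gets) (cedar / alder / ash / oak / none)
3. left-handed product present, with what was taken out counted in, in percent of the left-handed substrate and right-handed substrate together first charged, after alder
4. left-handed product present, with what was taken out counted in, in percent of the left-handed substrate and right-handed substrate together first charged, after ash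

1. I assumed that the two substrate hands stay equal, the right-handed form refilling the left-handed one. Then dy/dt = k(1 − y), a pseudo-first-order law whose k follows partner, so E is the time integral of k. The violet and amber runs, with different substrate charges, both read 14.6 % at 12.0 min, so E follows one curve in time.

2. Start: over its first reading, the violet run's E rose at s = 0.0272 /min.

3. Knee: from 12.0 min to 25.0 min E rose from 0.158 to 0.208, a slope of 0.00388 /min, less than at the start. An exponential fade between those two mid-times gave τ = 8.98 min, a reading with the scatter in it.

4. Level: the fading tail adds 0.0169, so E∞ = 0.225, or y = 20.2 %. At 30 min I reckoned E = 0.215, or y = 19.4 %.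

5. If partner fades first-order, its integral is its charge times τ. So I carried the dose constant g = E∞/c, the ceiling of E per molar of partner charged: 0.563 /M.

6. Oak and alder run up to the ceiling, a gain of 0.80 percentage points, less than 2 points. Cedar gains 1 point. Ash adds a second dose, giving 36.3 %.

The forecast gave 20.5 %, ash, 32 % after alder and 43 % after ash, holding: “Partner apparently relaxes quickly to a small active share, with dormant form in equilibrium, and is not dead.” My reckoning shared its choice but stood lower, at 19.4 % at 30 min, 20.2 % after alder and 36.3 % after ash.

The simulation gave 18.4 % and ash, with gains of 0.52 points for cedar, 0.41 points for oak and 16 points for ash; alder reached 18.9 % and ash 34.4 %.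

    left-handed substrate ⇌ right-handed substrate (k = 0.0934 /s)
    partner + right-handed substrate → right-handed product (k = 3.07 × 10⁻⁵ /M/s)
    partner + left-handed substrate → left-handed product (k = 0.00253 /M/s)
    partner ⇌ dormant form (K = 0.131, k = 0.00114 /s)
    partner → decomposition product (k = 5.29 × 10⁻⁶ /s)
    partner → decomposed reagent (k = 0.00218 /s)

At 30.0 min the violet flask held 81.3 % of its left-handed substrate but 2.03 % of its partner, because partner wore away, partly into decomposed reagent. Without the wearing the flask gave 59.4 %, and without the decomposed-reagent step 49.5 %. Carried to ash, g gave 36.3 % against 34.4 %. For the neighbour flask with 1.0 M of partner, g with the same faded share gives E = 0.539, or 41.7 %; the simulation gave 40.2 %.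

All runs were generated by integration with constants of no real substance; the scatter is artificial.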